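The readings come from a simulation for substances that don't exist, and the scatter is random.

The vessel was a closed, stirred flask at constant volume and temperature, and I had earlier runs to go on before charging it with E and G to make Q.

| flask | E | G | remark | time |
|---|---|---|---|---|
| Saturday's | 0.050 M | 0.020 M | run made earlier |  |
| Wednesday's | 0.050 M | 0.045 M | run made earlier |  |
| Friday's | 0.10 M | 0.030 M | run made earlier |  |
| flask | 0.050 M | 0.0300 M |  | 8.0 min |

| run | time / min | E / % | Q / % |
|---|---|---|---|
| Saturday's | 1.33 | 96.2 | 2.9 |
| Saturday's | 3.00 | 97.3 | 2.1 |
| Saturday's | 6.00 | 97.3 | 3.1 |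
| Saturday's | 10.0 | 96.9 | 2.8 |
| Wednesday's | 1.33 | 89.6 | 7.6 |
| Wednesday's | 3.00 | 89.5 | 7.8 |
| Wednesday's | 6.00 | 90.5 | 8.1 |
| Wednesday's | 10.0 | 89.9 | 7.8 |
| Friday's | 1.33 | 92.7 | 6.3 |
| Friday's | 3.00 | 91.7 | 6.0 |
| Friday's | 6.00 | 93.2 | 6.3 |
| Friday's | 10.0 | 92.0 | 6.6 |

(readings scatter by 0.5 percentage points)

1. at 8.0 min, what has stopped the reaction, if anything has (G has run out first / all of E has reacted / it is still moving / forward and back rates have come level)
2. share of the E used up at 8.0 min
3. Q at 8.0 min, in percent of the E charged
4. amount of Q if the flask were left three thousand times as long, in percent of the E charged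

- the numbers in the tables scatter by 0.5 percentage points (one standard deviation)
- the reaction counts as stopped when no species that holds the E changes by six tenths of a point or more over the second half of the time

Saturday's, Wednesday's and Friday's runs were flat within the scatter from their first reading at 1.33 min, and the asked time of 8.0 min is 6.02 times that, so I expected a plateau and asked how high it stands. I had two ways of reckoning that height. The first reads across from Friday's run, which carried the flask's G of 0.030 M at twice the E and held a mean Q of 6.30%. The second stays at the flask's E of 0.050 M, where Saturday's mean Q of 2.73% and Wednesday's of 7.83% bracket the flask's G. From these I read the charge exponent n, the slope of ln(plateau Q) against ln(G charged) between two runs at the same E, as 1.30, which puts the flask at 4.62%.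

The two ways part by 1.7 percentage points, while one reading scatters by 0.5 points. Friday's is the one that cheats: its percent stands higher than mine, so the percent itself moves with the E charged, and that run differs from the flask in exactly this setting. I committed to 4.62%, and to the same figure at long times. The same reckoning on E used, from 3.08% and 10.1%, gave me 5.58%.

The forecast said G has run out first, with 5.6% of E used, Q at 4.7% and 4.7% on the long stay, holding that “a parasitic loss destroys G quickly”. Its Q stands slightly above mine.

The flask's answer was: G has run out first, with 5.46% of E used, Q at 4.63% and 4.63% on the long stay, against the 4.62% that n gave.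

    E + G → Q (k = 0.120 M⁻¹ s⁻¹)
    G → X (k = 0.110 s⁻¹)
    E + G + Q → 2 Q (k = 110 M⁻² s⁻¹)
    G + Q → J (k = 1.70 M⁻¹ s⁻¹)

G, the limiting reagent, stood at 0.208% of its charge by 0.800 min and at 0% by 8.00 min, so the first minute was the one to watch. The falling G was the main reason the flask stopped: with G held at its charge, conversion of E reached 99.3% against 5.46%. Carried to a flask with 0.12 M of G, n gave 28.0% of Q, and that flask held 30.2%.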